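# Proposal: total synthesis of CNP0365569.2 by acetylenic oxy-Cope ring expansion of a carvone-derived cyclohexenol

## The problem

The target is a furanoheliangolide. Its ten-membered carbocycle (C1–C10, germacrane numbering) is bridged by an oxygen between C3 and C10, so that O, C10, C1, C2 and C3 form a 3(2H)-furanone. It also carries a trans-fused α-methylene-γ-butyrolactone on C6/C7, a cis (Z) C4=C5 olefin conjugated to the furanone, a methacrylate on C8 and an acetate on C9.

Five contiguous stereocentres run from C6 to C10 (6R,7S,8S,9S,10S), and C10 is quaternary, carrying a methyl group and the bridging oxygen. Only C7 is easily bought from the chiral pool. The plan must therefore let C7 set C8, C8 set C10, and C10 (through the shape of the ring) set the oxygens at C9 and C8, while C7 also sets C6.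

The methylene lactone and the methacrylate are Michael acceptors, the acetate sits beside a tertiary carbinol carbon and can migrate, and the furanone is a cross-conjugated dienone. None of these tolerates strong base, organolithium reagents or hydride, so all must be installed after the skeleton is complete, and transannular reactions of the medium ring must be avoided.

The central difficulty is the medium ring itself, because direct closure of a ten-membered ring with a cis trisubstituted olefin is costly in both entropy and strain. The feature that offers a way round is that C3–C8, with the C4 methyl, the cis C4=C5 olefin and the three-carbon branch on C7, are a carvone in disguise. C1 and C3 are a 1,3-diketone masked in the furanone beside the oxygenated quaternary C10. An ynol ether C1≡C2 on C3 and an enol ether C9=C10 on C8 therefore make a 3-oxy-1,5-enyne in which a [3,3] shift exchanges the ring bond C3–C8 for C1–C10 and turns the six-membered ring into the ten-membered one.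

## Retrosynthesis

**Furanone (26 ⇒ 25).** The C3–O bond of the furanone is cut and C1 is returned to an ethyl enol ether, which gives the hydroxy vinylogous ester 25. This cut comes first because the oxygen bridge cannot exist while C8=C9 is an E olefin (a trans double bond would sit in a nine-membered oxacycle), and because it lets the most delicate ring appear last under mild acid. The forward step only asks the C10 hydroxyl to add to C3 and water and ethanol to leave.

**Esters and the C8/C9 oxygens (25 ⇒ 24 ⇒ 23 ⇒ 22).** The acetate C–O bond at C9 is cut, then the C8–O bond of the methacrylate back to the 8,9-epoxide 23, then the epoxide back to the E olefin of lactone 22. The two oxygens are related as in an anti addition to an E olefin, so a syn dihydroxylation alone cannot serve, whereas an epoxide opened once with inversion can. Using methacrylic acid itself as the nucleophile saves a hydrolysis and a selective acylation. The free C10 hydroxyl is the handle: it must deliver the oxidant to the outer face of the olefin and then, as a titanium alkoxide, steer the acid to C8.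

**Lactone (22 ⇒ 19 ⇒ 18 ⇒ 16).** The lactone is opened to the 6,12-diol (triol 19), the silyl ethers are restored (18), and the C6–O bond is cut to give 16. C6 is γ to the C3 ketone through C4=C5, and 16 has no α′ hydrogen, so vinylogous enolisation can occur only there. Carrying a C6 oxygen through the ring expansion instead would need a 4-oxygenated carvone that is not at hand. The forward reaction must bring oxygen to C6 trans to the C7 branch.

**Ring expansion (16 ⇒ 13).** The C1–C10 bond is cut and the C3–C8 bond re-formed, which contracts the ten-membered vinylogous ester to cyclohexenol 13. Unlike any single-bond cut for a cyclisation, this removes the medium ring altogether, keeps the cis olefin inside a six-membered ring, and reduces the quaternary C10 to an enol ether geometry plus the C8 stereocentre. The forward reaction must be a suprafacial [3,3] shift with E selectivity at C8=C9.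

**Alkyne (13 ⇒ 10 + 11).** The C2–C3 bond is cut to ketone 10 and ethoxyacetylene 11. Only a clean 1,2-addition is required, since the configuration created at C3 disappears in the next step.

**Side chain (10 ⇒ 9 ⇒ 8 ⇒ 5 + 6).** The O–Si bond of the enol ether is cut to methyl ketone 9, the ketone is taken back to the terminal olefin of 8, and the C8–C9 bond is cut to 5 and allyl bromide 6. Allyl is preferred to propargyl because oxidation of a monosubstituted olefin spares the other two olefins, whereas hydrating an α-propargyl ketone invites furan formation. The forward reactions must alkylate trans to the C7 branch and enolise the methyl ketone towards C9 with Z geometry.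

**C12 oxygen (5 ⇒ 4 ⇒ 2 ⇒ 1).** The silyl ether and the C12–O bond are cut back through chloride 2 to (S)-carvone 1. This oxidation is placed first because carvone is the only compound of the route in which the isopropenyl group is the sole electron-rich olefin.

## Roads not taken

**Alternative 1:** The cut is the C4=C5 double bond. In the forward direction the second-generation Hoveyda–Grubbs catalyst would join an isopropenyl group on furanone carbon C3 with a vinyl group on C6, release ethylene and close the carbocycle as acetonide A1.
- Merits: the route is convergent; furanone, lactone and all five stereocentres are in place before the ring is closed; no late C–H oxidation is needed; only the Z olefin fits the bridged bicycle.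
- Weak points for this target:
  - a trisubstituted olefin must be formed from a 1,1-disubstituted, furanone-conjugated (electron-poor) alkene;
  - the exocyclic methylene of the lactone is a third olefin that can enter metathesis;
  - closure of a strained bridged ten-membered ring competes with oligomerisation;
  - after closure the cis 8,9-diol must be differentiated (methacrylate on C8, acetate on C9) under risk of acyl migration;
  - the open-chain precursor with five contiguous stereocentres is long to make.
- Comparison: this road is better in convergence and in settling the oxygens at C6, C8 and C9 early. The adopted plan sets against it a ring made by ring expansion (no entropic penalty), a cis olefin and C7 bought with carvone, C10 set by chirality transfer, and eight steps to the carbocycle. It pays with late oxygenations.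

**Alternative 2:** The cut removes the O–C10 and C9–C10 bonds and restores an O–C7 bond, which contracts the oxa-bridged ring to a dihydropyran carrying a diazoketone. In the forward direction Cu(hfacac)2 would generate a carbenoid at C10, the ring oxygen would trap it, and the oxonium ylide would shift its alkoxyvinyl arm [2,3] to give A2.
- Merits: the oxygen bridge, the quaternary C10 and the C9 oxygen are created in one ring-expanding step; no macrocyclisation is needed; the reaction class has good precedent for oxa-bridged medium rings.
- Weak points for this target: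
  - A2 has no C11–C13 branch on C7 and no oxygen on C8, only an unfunctionalised cis C7=C8 olefin that would need a regio- and stereoselective carbo-oxygenation on the medium ring;
  - its five-membered ring is a saturated ketone that still has to be dehydrogenated to the furanone;
  - a [1,2] shift and olefin isomers can compete in the key step.
- Comparison: this road is stronger for C9, C10 and the bridge, which cost the adopted plan its last four steps. The adopted plan delivers C7 with its branch, the C4 methyl and the cis C4=C5 olefin from the first step, which A2 would have to acquire late.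

**Alternative 3:** The cut removes the C1–C2 and O–C3 bonds of an isoxazole that stands for the 1,3-diketone. In the forward direction a primary nitro group at C1 would be dehydrated (PhNCO, Et3N) to a nitrile oxide that adds across the terminal C2–C3 alkyne and closes isoxazole and carbocycle together as A3.
- Merits: lactone ring, C8/C9 acetonide and C10 are in place before ring closure; the tether fixes the regiochemistry; the isoxazole is a robust mask, more so than the acid-labile vinylogous ester of the adopted plan.
- Weak points for this target:
  - a ten-membered ring bridging the 3- and 5-positions of an isoxazole is strained, so high dilution is needed and nitrile oxide dimerisation competes;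
  - the later N–O cleavage (for example with Mo(CO)6) and enaminone hydrolysis must spare the enone and lactone;
  - A3 still lacks the exocyclic methylene;
  - the linear precursor is long.
- Comparison: this road is better in the robustness of the masked diketone and in making no stereocentre late. The adopted plan sets against it ring formation without a strained macrocyclisation and a much shorter path to the carbocycle.

Key step: step 8

Remark on numbering: germacrane numbering is used for the target and all ten-membered compounds (C1 ketone, C3 furanone carbon on the bridging oxygen, C4 with methyl C15, C6 lactone oxygen, C10 with methyl C14, C11=C13, C12 lactone carbonyl). Six-membered compounds are named as carvone derivatives (C1 carbonyl, C5 side chain, C6 α′ carbon, C10 the allylic carbon that becomes C12).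

Assumption: lithium ethoxyacetylide adds to ketone 10 anti to the axial C8–H, giving the C3 configuration drawn for 13. The C3 epimer would serve equally, because C3 becomes the carbonyl carbon in step 8.

## Route

Step 1
Reactants: 1 (S)-(+)-carvone
Product: 2 (S)-10-chlorocarvone
Conditions: Ca(OCl)2, CO2 (s), CH2Cl2/H2O, 0 °C
Reagents that add atoms: calcium hypochlorite, [Ca+2].[O-]Cl.[O-]Cl
Why: Ene-type allylic chlorination of the electron-rich 1,1-disubstituted olefin by hypochlorous acid made in situ; the conjugated ring olefin is inert and C7 is untouched.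

Step 2
Reactants: 2 (S)-10-chlorocarvone
Product: 4 (S)-10-hydroxycarvone, via acetate 3 (not isolated)
Conditions: KOAc, Bu4NI (cat.), DMF, 50 °C; then K2CO3, MeOH, 0 °C → rt
Reagents that add atoms: potassium acetate, CC(=O)[O-].[K+]
Why: SN2 displacement of the allylic chloride by acetate (the SN2′ path gives the same product) followed by mild transesterification; both are standard and leave the enone intact.

Step 3
Reactants: 4 (S)-10-hydroxycarvone
Product: 5 (S)-10-(tert-butyldimethylsilyloxy)carvone
Conditions: TBSCl, imidazole, CH2Cl2, rt
Reagents that add atoms: tert-butyldimethylsilyl chloride, CC(C)(C)[Si](C)(C)Cl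
Why: Standard silylation of a primary alcohol; the ether survives amide bases, organolithium reagents and KH and is cleaved by fluoride in step 10.

Step 4
Reactants: 5 (S)-10-(tert-butyldimethylsilyloxy)carvone; 6 allyl bromide
Product: 8 (5S,6R)-6-allyl-10-(tert-butyldimethylsilyloxy)carvone, via lithium enolate 7 (not isolated)
Conditions: LiN(iPr)2, THF, −78 °C; then 6, −78 → 0 °C
Reagents that add atoms: none
Why: Kinetic α′-deprotonation gives the cross-conjugated enolate, which is alkylated anti to the adjacent C5 substituent (enolate alkylation); any cis isomer can be epimerised by base to the diequatorial trans compound.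

Step 5
Reactants: 8 (5S,6R)-6-allyl-10-(tert-butyldimethylsilyloxy)carvone
Product: 9 (5S,6R)-10-(tert-butyldimethylsilyloxy)-6-(2-oxopropyl)carvone
Conditions: PdCl2 (cat.), CuCl, O2 (1 atm), DMF/H2O, rt
Reagents that add atoms: water, O
Why: Wacker–Tsuji oxidation is selective for the monosubstituted terminal olefin; the 1,1-disubstituted and the conjugated olefin do not react.

Step 6
Reactants: 9 (5S,6R)-10-(tert-butyldimethylsilyloxy)-6-(2-oxopropyl)carvone
Product: 10 (5S,6S)-10-(tert-butyldimethylsilyloxy)-6-[(Z)-2-(triisopropylsilyloxy)prop-1-enyl]carvone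
Conditions: iPr3SiOTf, Et3N, CH2Cl2, 0 °C → rt
Reagents that add atoms: triisopropylsilyl triflate, CC(C)[Si](C(C)C)(C(C)C)OS(=O)(=O)C(F)(F)F
Why: Soft enolisation with silyl triflate and amine favours the more substituted enol ether, and the Z isomer (ring carbon cis to oxygen, trans to methyl) is favoured because the branched ring carbon avoids the methyl group. The ring ketone, whose only α′ hydrogen is a hindered methine, should not compete; isomers are separable on base-washed silica.

Step 7
Reactants: 10 (5S,6S)-10-(tert-butyldimethylsilyloxy)-6-[(Z)-2-(triisopropylsilyloxy)prop-1-enyl]carvone; 11 ethoxyacetylene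
Product: 13 (1S,5S,6S)-5-[3-(tert-butyldimethylsilyloxy)prop-1-en-2-yl]-1-(ethoxyethynyl)-2-methyl-6-[(Z)-2-(triisopropylsilyloxy)prop-1-enyl]cyclohex-2-en-1-ol, via lithium ethoxyacetylide 12 (not isolated)
Conditions: n-BuLi, THF, −78 °C; then 10, −78 → −40 °C; NH4Cl (aq)
Reagents that add atoms: none
Why: 1,2-Addition of a lithium acetylide to the enone carbonyl at low temperature (anhydrous CeCl3 can be added if enolisation competes); the small nucleophile attacks axially, so the alkynyl group ends cis to the C6 side chain. The acid-sensitive carbinol is used at once.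

Step 8
Reactants: 13 (1S,5S,6S)-5-[3-(tert-butyldimethylsilyloxy)prop-1-en-2-yl]-1-(ethoxyethynyl)-2-methyl-6-[(Z)-2-(triisopropylsilyloxy)prop-1-enyl]cyclohex-2-en-1-ol
Product: 16 (7S,10S)-12-(tert-butyldimethylsilyloxy)-1-ethoxy-10-(triisopropylsilyloxy)germacra-1E,4Z,8E,11(13)-tetraen-3-one, via potassium alkoxide 14 (not isolated), via potassium allenolate 15 (not isolated)
Conditions: KH, 18-crown-6, THF, 0 °C → rt; NH4Cl (aq), −78 °C
Reagents that add atoms: none
Why: Proposed new method: KH with 18-crown-6 gives the free potassium alkoxide 14, whose charge weakens the C3–C8 bond and drives a concerted [3,3] shift through a six-centre transition state in which the ynol ether terminus C1 bonds to the enol ether carbon C10 while C3–C8 breaks, the driving force being the conjugated allenolate 15; the closest known reaction type is the anionic acetylenic oxy-Cope ring expansion of 1-alkynyl-2-alkenylcycloalkanols to cycloalkenones through allenolates, and the extension lies in pairing an oxygen-substituted alkyne with a fully substituted silyl enol ether terminus, both of which are spectators to the bond reorganisation. The ten-membered ring is formed by four-atom expansion of the six-membered ring, not by end-to-end cyclisation, so neither high dilution nor a ring-closure rule applies. The only new stereocentre, C10, is controlled by C8: the shift is suprafacial on the C8–C9–C10 unit, the C8–H bond lies in the plane of the enol ether (the other rotamer would press C7 against the cis silyloxy group), C7 therefore ends trans to C10 (E C8=C9), and with the Z enol ether this fixes C1–C10 bond formation on the face that gives 10S. The selectivity needed is E over Z at C8=C9 together with retention of the enol ether geometry; allylic strain against the bulky triisopropylsilyloxy group secures the first, and the same bulk blocks oxygen-to-oxygen silyl transfer to the alkoxide. The reacting conformer of 14 is the half-chair with the alkynyl group pseudo-equatorial and the C7 and C8 substituents pseudo-axial; the C3 epimer would react from its all-equatorial conformer and give the same product. The cis C4=C5 olefin is carried over unchanged from the six-membered ring. Cold protonation of 15 at the central allene carbon C2 gives vinylogous ester 16.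

Step 9
Reactants: 16 (7S,10S)-12-(tert-butyldimethylsilyloxy)-1-ethoxy-10-(triisopropylsilyloxy)germacra-1E,4Z,8E,11(13)-tetraen-3-one
Product: 18 (6R,7S,10S)-12-(tert-butyldimethylsilyloxy)-1-ethoxy-6-hydroxy-10-(triisopropylsilyloxy)germacra-1E,4Z,8E,11(13)-tetraen-3-one, via triethylsilyl dienol ether 17 (not isolated)
Conditions: Et3SiOTf, Et3N, CH2Cl2, −78 → 0 °C; filtration through basic alumina; then DMDO, acetone, −78 °C; NaHCO3 (aq)
Reagents that add atoms: dimethyldioxirane, CC1(C)OO1
Why: Vinylogous Rubottom oxidation: the ketone has no α′ hydrogen, so soft enolisation can only remove a C6 hydrogen and give the extended dienol ether 17, whose distal C5=C6 bond is the least hindered electron-rich site for the dioxirane (C4 is fully substituted and shielded by the silyloxy group). Peripheral attack anti to the C7–C8 ring bond, with C7–H in the plane of the diene, places the hydroxyl trans to the C7 branch (6R); any C6 silyl ether formed by silyl transfer is cleaved in step 10.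

Step 10
Reactants: 18 (6R,7S,10S)-12-(tert-butyldimethylsilyloxy)-1-ethoxy-6-hydroxy-10-(triisopropylsilyloxy)germacra-1E,4Z,8E,11(13)-tetraen-3-one
Product: 19 (6R,7S,10S)-1-ethoxy-6,10,12-trihydroxygermacra-1E,4Z,8E,11(13)-tetraen-3-one
Conditions: Bu4NF, THF, 0 → 50 °C
Reagents that add atoms: none
Why: Fluoride-mediated desilylation: the primary silyl ether is cleaved quickly and the hindered tertiary one on warming; vinylogous ester, enone and olefins are inert to fluoride.

Step 11
Reactants: 19 (6R,7S,10S)-1-ethoxy-6,10,12-trihydroxygermacra-1E,4Z,8E,11(13)-tetraen-3-one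
Product: 22 (6R,7S,10S)-1-ethoxy-10-hydroxy-3-oxogermacra-1E,4Z,8E,11(13)-tetraen-12,6-olide, via enal 20 (not isolated), via lactol 21 (not isolated)
Conditions: PhI(OAc)2, TEMPO (cat.), CH2Cl2, rt
Reagents that add atoms: none
Why: Oxoammonium oxidation is selective for the primary allylic alcohol; enal 20 is captured by the C6 hydroxyl as the five-membered lactol 21, which is oxidised on to the α-methylene lactone (oxidative lactonisation of a 1,4-diol) with retention at C6. The tertiary alcohol is inert.

Step 12
Reactants: 22 (6R,7S,10S)-1-ethoxy-10-hydroxy-3-oxogermacra-1E,4Z,8E,11(13)-tetraen-12,6-olide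
Product: 23 (6R,7S,8R,9S,10S)-8,9-epoxy-1-ethoxy-10-hydroxy-3-oxogermacra-1E,4Z,11(13)-trien-12,6-olide
Conditions: VO(acac)2 (cat.), t-BuOOH, CH2Cl2, 0 °C → rt
Reagents that add atoms: tert-butyl hydroperoxide, CC(C)(C)OO
Why: Hydroxyl-directed epoxidation of a tertiary allylic alcohol: only C8=C9 is allylic to a free hydroxyl, so the other olefins are spared. Because the ring bond C10–C1 must lie over one face of the E olefin, the C10 hydroxyl can reach only the opposite, outer face, which sets the C9–O bond in its final configuration (8R,9S epoxide).

Step 13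
Reactants: 23 (6R,7S,8R,9S,10S)-8,9-epoxy-1-ethoxy-10-hydroxy-3-oxogermacra-1E,4Z,11(13)-trien-12,6-olide
Product: 24 (6R,7S,8S,9S,10S)-1-ethoxy-9,10-dihydroxy-8-(methacryloyloxy)-3-oxogermacra-1E,4Z,11(13)-trien-12,6-olide
Conditions: Ti(OiPr)4, methacrylic acid, BHT (cat.), CH2Cl2, rt
Reagents that add atoms: methacrylic acid, CC(=C)C(O)=O
Why: Titanium-mediated opening of a 2,3-epoxy alcohol by a carboxylic acid: the titanium alkoxide of the C10 hydroxyl activates the epoxide and the carboxylate attacks C8 (the position remote from the carbinol carbon; C9 is neopentyl) with inversion, which sets 8S and installs the methacrylate directly.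

Step 14
Reactants: 24 (6R,7S,8S,9S,10S)-1-ethoxy-9,10-dihydroxy-8-(methacryloyloxy)-3-oxogermacra-1E,4Z,11(13)-trien-12,6-olide
Product: 25 (6R,7S,8S,9S,10S)-9-acetoxy-1-ethoxy-10-hydroxy-8-(methacryloyloxy)-3-oxogermacra-1E,4Z,11(13)-trien-12,6-olide
Conditions: Ac2O, DMAP (cat.), pyridine, CH2Cl2, 0 °C
Reagents that add atoms: acetic anhydride, CC(=O)OC(C)=O
Why: Acylation of the only secondary hydroxyl; the tertiary C10 alcohol does not react under these conditions, and the low temperature limits 1,2-migration of the neighbouring C8 ester.

Step 15
Reactants: 25 (6R,7S,8S,9S,10S)-9-acetoxy-1-ethoxy-10-hydroxy-8-(methacryloyloxy)-3-oxogermacra-1E,4Z,11(13)-trien-12,6-olide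
Product: 26 CNP0365569.2
Conditions: TsOH·H2O (cat.), THF/H2O, rt
Reagents that add atoms: water, O
Why: Acid-catalysed addition of the C10 hydroxyl to the C3 carbonyl with loss of water and ethanol from the vinylogous ester (cyclodehydration of an α′-hydroxy 1,3-diketone equivalent to a 3(2H)-furanone). With C8 and C9 now sp3 the bridge closes without a trans olefin in the oxacycle, and the mild acid leaves esters, lactone and the Z olefin untouched.

## Compound list

1 | (S)-(+)-carvone, (5S)-2-methyl-5-(prop-1-en-2-yl)cyclohex-2-en-1-one | CC1=CC[C@@H](CC1=O)C(C)=C | starting material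
2 | (S)-10-chlorocarvone, (5S)-5-(3-chloroprop-1-en-2-yl)-2-methylcyclohex-2-en-1-one | CC1=CC[C@@H](CC1=O)C(=C)CCl | intermediate
3 | (S)-10-acetoxycarvone | CC1=CC[C@@H](CC1=O)C(=C)COC(C)=O | intermediate (not isolated)
4 | (S)-10-hydroxycarvone, (5S)-5-(3-hydroxyprop-1-en-2-yl)-2-methylcyclohex-2-en-1-one | CC1=CC[C@@H](CC1=O)C(=C)CO | intermediate
5 | (S)-10-(tert-butyldimethylsilyloxy)carvone | CC1=CC[C@@H](CC1=O)C(=C)CO[Si](C)(C)C(C)(C)C | intermediate
6 | allyl bromide | C=CCBr | starting material
7 | lithium enolate of 5 (C1–C6 enolate, cross-conjugated) | CC1=CC[C@@H](C=C1[O-])C(=C)CO[Si](C)(C)C(C)(C)C.[Li+] | intermediate (not isolated)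
8 | (5S,6R)-6-allyl-10-(tert-butyldimethylsilyloxy)carvone (allyl trans to the C5 side chain) | CC1=CC[C@@H]([C@@H](CC=C)C1=O)C(=C)CO[Si](C)(C)C(C)(C)C | intermediate
9 | (5S,6R)-10-(tert-butyldimethylsilyloxy)-6-(2-oxopropyl)carvone | CC1=CC[C@@H]([C@@H](CC(C)=O)C1=O)C(=C)CO[Si](C)(C)C(C)(C)C | intermediate
10 | (5S,6S)-10-(tert-butyldimethylsilyloxy)-6-[(Z)-2-(triisopropylsilyloxy)prop-1-enyl]carvone | CC1=CC[C@@H]([C@@H](/C=C(/C)O[Si](C(C)C)(C(C)C)C(C)C)C1=O)C(=C)CO[Si](C)(C)C(C)(C)C | intermediate
11 | ethoxyacetylene (ethoxyethyne) | CCOC#C | starting material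
12 | lithium ethoxyacetylide | CCOC#C[Li] | intermediate (not isolated)
13 | (1S,5S,6S)-5-[3-(tert-butyldimethylsilyloxy)prop-1-en-2-yl]-1-(ethoxyethynyl)-2-methyl-6-[(Z)-2-(triisopropylsilyloxy)prop-1-enyl]cyclohex-2-en-1-ol (alkynyl cis to the C6 side chain) | CCOC#C[C@@]1(O)C(C)=CC[C@H](C(=C)CO[Si](C)(C)C(C)(C)C)[C@H]1/C=C(\O[Si](C(C)C)(C(C)C)C(C)C)C | intermediate (precursor of the key step)
14 | potassium alkoxide of 13 | CCOC#C[C@@]1([O-])C(C)=CC[C@H](C(=C)CO[Si](C)(C)C(C)(C)C)[C@H]1/C=C(\O[Si](C(C)C)(C(C)C)C(C)C)C.[K+] | intermediate (not isolated)
15 | potassium (7S,10S)-12-(tert-butyldimethylsilyloxy)-1-ethoxy-10-(triisopropylsilyloxy)germacra-1,2,4Z,8E,11(13)-pentaen-3-olate (allenolate) | CCOC1=C=C([O-])/C(C)=C\C[C@H](C(=C)CO[Si](C)(C)C(C)(C)C)/C=C/[C@]1(C)O[Si](C(C)C)(C(C)C)C(C)C.[K+] | intermediate (not isolated)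
16 | (7S,10S)-12-(tert-butyldimethylsilyloxy)-1-ethoxy-10-(triisopropylsilyloxy)germacra-1E,4Z,8E,11(13)-tetraen-3-one | CCO/C1=C/C(=O)/C(C)=C\C[C@H](C(=C)CO[Si](C)(C)C(C)(C)C)/C=C/[C@]1(C)O[Si](C(C)C)(C(C)C)C(C)C | intermediate (product of the key step)
17 | (7S,10S)-12-(tert-butyldimethylsilyloxy)-1-ethoxy-3-(triethylsilyloxy)-10-(triisopropylsilyloxy)germacra-1,3,5,8E,11(13)-pentaene (C3=C4 and C5=C6 drawn ring-cis) | CCO/C1=C/C(O[Si](CC)(CC)CC)=C(C)\C=C/[C@H](C(=C)CO[Si](C)(C)C(C)(C)C)/C=C/[C@]1(C)O[Si](C(C)C)(C(C)C)C(C)C | intermediate (not isolated)
18 | (6R,7S,10S)-12-(tert-butyldimethylsilyloxy)-1-ethoxy-6-hydroxy-10-(triisopropylsilyloxy)germacra-1E,4Z,8E,11(13)-tetraen-3-one | CCO/C1=C/C(=O)/C(C)=C\[C@@H](O)[C@H](C(=C)CO[Si](C)(C)C(C)(C)C)/C=C/[C@]1(C)O[Si](C(C)C)(C(C)C)C(C)C | intermediate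
19 | (6R,7S,10S)-1-ethoxy-6,10,12-trihydroxygermacra-1E,4Z,8E,11(13)-tetraen-3-one | CCO/C1=C/C(=O)/C(C)=C\[C@@H](O)[C@H](C(=C)CO)/C=C/[C@]1(C)O | intermediate
20 | (6R,7S,10S)-1-ethoxy-6,10-dihydroxy-3-oxogermacra-1E,4Z,8E,11(13)-tetraen-12-al | CCO/C1=C/C(=O)/C(C)=C\[C@@H](O)[C@H](C(=C)C=O)/C=C/[C@]1(C)O | intermediate (not isolated)
21 | 12-lactol of 20 (6,12-epoxy-12-hydroxy compound, mixture at C12) | CCO/C1=C/C(=O)/C(C)=C\[C@H]2OC(O)C(=C)[C@@H]2/C=C/[C@]1(C)O | intermediate (not isolated)
22 | (6R,7S,10S)-1-ethoxy-10-hydroxy-3-oxogermacra-1E,4Z,8E,11(13)-tetraen-12,6-olide | CCO/C1=C/C(=O)/C(C)=C\[C@H]2OC(=O)C(=C)[C@@H]2/C=C/[C@]1(C)O | intermediate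
23 | (6R,7S,8R,9S,10S)-8,9-epoxy-1-ethoxy-10-hydroxy-3-oxogermacra-1E,4Z,11(13)-trien-12,6-olide | CCO/C1=C/C(=O)/C(C)=C\[C@H]2OC(=O)C(=C)[C@@H]2[C@H]3O[C@@H]3[C@]1(C)O | intermediate
24 | (6R,7S,8S,9S,10S)-1-ethoxy-9,10-dihydroxy-8-(methacryloyloxy)-3-oxogermacra-1E,4Z,11(13)-trien-12,6-olide | CCO/C1=C/C(=O)/C(C)=C\[C@H]2OC(=O)C(=C)[C@@H]2[C@H](OC(=O)C(C)=C)[C@H](O)[C@]1(C)O | intermediate
25 | (6R,7S,8S,9S,10S)-9-acetoxy-1-ethoxy-10-hydroxy-8-(methacryloyloxy)-3-oxogermacra-1E,4Z,11(13)-trien-12,6-olide | CCO/C1=C/C(=O)/C(C)=C\[C@H]2OC(=O)C(=C)[C@@H]2[C@H](OC(=O)C(C)=C)[C@H](OC(C)=O)[C@]1(C)O | intermediate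
26 | CNP0365569.2, (6R,7S,8S,9S,10S)-9-acetoxy-3,10-epoxy-8-(methacryloyloxy)-1-oxogermacra-2,4Z,11(13)-trien-12,6-olide | C=C(C)C(=O)O[C@H]1[C@H]2C(=C)C(=O)O[C@@H]2/C=C(/C)C2=CC(=O)[C@@](C)(O2)[C@H]1OC(C)=O | target

## Step count and risk

Total: 15 steps. Longest linear sequence: 15 steps from 1 (6 and 11 are bought).

**Step 8 (key step, proposed new method).** Three processes may defeat it:
- retro-addition of the acetylide from the potassium alkoxide, because both termini of the enyne are electron-rich and the shift may be slow;
- transfer of the silyl group from the enol ether oxygen to the alkoxide, which switches off the acceleration;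
- reaction through the rotamer that leads to a Z C8=C9 olefin, with loss of chirality transfer to C10.

Fallback by known reactions, from 10 back to 16. (Z)-2-Ethoxyvinyllithium (from (Z)-1-bromo-2-ethoxyethene and t-BuLi) is added to 10 to give the ethoxyvinyl carbinol F1. KH and 18-crown-6 then effect the classical anionic oxy-Cope rearrangement of a 1,2-dialkenylcyclohexenol, and the enolate is trapped with Me3SiCl as the trimethylsilyl enol ether F2. Saegusa–Ito oxidation with Pd(OAc)2 introduces the C1=C2 double bond and returns 16. The ethoxy-bearing stereocentre of F2 is removed in that last operation, and C10 is set by the same chirality transfer.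

**Step 6.** Enolisation may go towards the methyl group, or give the E enol ether, or the ring enone may be silylated as well. The first wastes material; the second would later erode the configuration of C10.

Fallback, from 5 to 10. Bromoacetone is converted with iPr3SiOTf and Et3N into the bromo enol ether F3, which is purified as the single Z isomer. It is coupled with the lithium enolate of 5 (LiN(SiMe3)2; Pd2(dba)3 and P(t-Bu)3, zerovalent palladium catalysis; α-alkenylation of a ketone enolate). This installs the enol ether with position and geometry fixed and gives 10 after equilibration of the α′ carbon to the trans isomer, bypassing steps 4 to 6.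

**Step 9.** The oxidant may attack the dienol ether at C4 or C2 instead of C6, or enter C6 from the wrong face. The cis γ-hydroxy enone may also cyclise on acidic supports.

Fallback, from 16 to 18. If the oxidant enters from the other face, the same two operations give the 6-epimeric alcohol F4. A Mitsunobu reaction with 4-nitrobenzoic acid (PPh3, DIAD) inverts C6 to the 4-nitrobenzoate F5, and K2CO3 in methanol releases 18.

**Step 10.** Cleavage of the hindered tertiary silyl ether may be incomplete, or the forcing fluoride treatment may degrade the base-sensitive hydroxy enone.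

Fallback, from 18 to 26, keeping C10 silylated to the end:
- Bu4NF at 0 °C removes only the primary silyl ether to give the diol F6.
- PhI(OAc)2 with TEMPO gives the silylated lactone F7.
- OsO4 with NMO dihydroxylates the outer face of C8=C9 to the diol F8.
- A Mitsunobu reaction with methacrylic acid at the less hindered C8 hydroxyl gives, with inversion, the hydroxy methacrylate F9.
- Acetylation gives the acetate F10.
- Aqueous HF in MeCN cleaves the tertiary silyl ether and closes the furanone in one operation to give 26.

**Step 13.** The acid must approach C8 from the concave side of the trans-fused epoxide. If the opening is slow, the Lewis acid may instead promote transannular attack by C2 of the vinylogous ester, participation of the lactone carbonyl, or acyl migration.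

Fallback, from 22 to 24. OsO4 with NMO adds two hydroxyls to the outer face of the E olefin to give the triol F11 (C9 correct, C8 epimeric). A Mitsunobu reaction with methacrylic acid then esterifies the only unhindered secondary hydroxyl, C8, with inversion (C9 is neopentyl, C10 tertiary) and returns 24 without passing through the epoxide.

## Further compounds

F1 | step 8 | (Z)-2-ethoxyvinyl analogue of carbinol 13 | CCO/C=C\[C@@]1(O)C(C)=CC[C@H](C(=C)CO[Si](C)(C)C(C)(C)C)[C@H]1/C=C(\O[Si](C(C)C)(C(C)C)C(C)C)C
F2 | step 8 | 12-(tert-butyldimethylsilyloxy)-1-ethoxy-10-(triisopropylsilyloxy)-3-(trimethylsilyloxy)germacra-2,4Z,8E,11(13)-tetraene | CCO[C@H]1/C=C(O[Si](C)(C)C)\C(C)=C/C[C@H](C(=C)CO[Si](C)(C)C(C)(C)C)/C=C/[C@]1(C)O[Si](C(C)C)(C(C)C)C(C)C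
F3 | step 6 | (Z)-1-bromo-2-(triisopropylsilyloxy)prop-1-ene | C/C(O[Si](C(C)C)(C(C)C)C(C)C)=C/Br
F4 | step 9 | 6-epimer (6S) of alcohol 18 | CCO/C1=C/C(=O)/C(C)=C\[C@H](O)[C@H](C(=C)CO[Si](C)(C)C(C)(C)C)/C=C/[C@]1(C)O[Si](C(C)C)(C(C)C)C(C)C
F5 | step 9 | 6-O-(4-nitrobenzoate) of alcohol 18 | CCO/C1=C/C(=O)/C(C)=C\[C@@H](OC(=O)c2ccc(cc2)[N+](=O)[O-])[C@H](C(=C)CO[Si](C)(C)C(C)(C)C)/C=C/[C@]1(C)O[Si](C(C)C)(C(C)C)C(C)C
F6 | step 10 | (6R,7S,10S)-1-ethoxy-6,12-dihydroxy-10-(triisopropylsilyloxy)germacra-1E,4Z,8E,11(13)-tetraen-3-one | CCO/C1=C/C(=O)/C(C)=C\[C@@H](O)[C@H](C(=C)CO)/C=C/[C@]1(C)O[Si](C(C)C)(C(C)C)C(C)C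
F7 | step 10 | (6R,7S,10S)-1-ethoxy-3-oxo-10-(triisopropylsilyloxy)germacra-1E,4Z,8E,11(13)-tetraen-12,6-olide | CCO/C1=C/C(=O)/C(C)=C\[C@H]2OC(=O)C(=C)[C@@H]2/C=C/[C@]1(C)O[Si](C(C)C)(C(C)C)C(C)C
F8 | step 10 | (8R,9S)-8,9-dihydroxy derivative of F7 | CCO/C1=C/C(=O)/C(C)=C\[C@H]2OC(=O)C(=C)[C@@H]2[C@@H](O)[C@H](O)[C@]1(C)O[Si](C(C)C)(C(C)C)C(C)C
F9 | step 10 | 10-O-triisopropylsilyl ether of 24 | CCO/C1=C/C(=O)/C(C)=C\[C@H]2OC(=O)C(=C)[C@@H]2[C@H](OC(=O)C(C)=C)[C@H](O)[C@]1(C)O[Si](C(C)C)(C(C)C)C(C)C
F10 | step 10 | 10-O-triisopropylsilyl ether of 25 | CCO/C1=C/C(=O)/C(C)=C\[C@H]2OC(=O)C(=C)[C@@H]2[C@H](OC(=O)C(C)=C)[C@H](OC(C)=O)[C@]1(C)O[Si](C(C)C)(C(C)C)C(C)C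
F11 | step 13 | (6R,7R,8R,9S,10S)-1-ethoxy-8,9,10-trihydroxy-3-oxogermacra-1E,4Z,11(13)-trien-12,6-olide | CCO/C1=C/C(=O)/C(C)=C\[C@H]2OC(=O)C(=C)[C@@H]2[C@@H](O)[C@H](O)[C@]1(C)O
A1 | alternative 1 | C8,C9-acetonide of 8,9-dihydroxy-3,10-epoxy-1-oxogermacra-2,4Z,11(13)-trien-12,6-olide | C=C1C(=O)O[C@@H]2/C=C(/C)C3=CC(=O)[C@@](C)(O3)[C@H]4OC(C)(C)O[C@H]4[C@@H]12
A2 | alternative 2 | 11-oxabicyclo[6.2.1]undecadienone with C10 quaternary centre, C9 4-methoxybenzyl ether and C6 tert-butyldimethylsilyl ether | [C@H]1(OCc2ccc(OC)cc2)\C=C/[C@H](O[Si](C)(C)C(C)(C)C)/C=C(/C)[C@@H]3CC(=O)[C@@]1(C)O3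
A3 | alternative 3 | ten-membered 3,5-bridged isoxazole with C10 trimethylsilyl ether, 6,12-lactone and C8,C9 acetonide | [C@]1(C)(O[Si](C)(C)C)c2cc(on2)/C(C)=C\[C@H]3OC(=O)C[C@@H]3[C@@H]4OC(C)(C)O[C@H]14
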